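**Retrosynthetic overview**

- The target is the trans-(2R,3R) 3-O-methyl dihydroflavonol. The last step frees C5–OH from its peri methyl ether and C6–OH and C3'–OH from benzyl ethers with BCl3.
- Ring C is the only ring made. It is closed late through O1–C2 by an intramolecular Mitsunobu etherification with inversion at C2 of an open-chain syn aldol. Rings A and B are bought as arenes.
- The strategy rests on C3. This sp3 carbon of ring C carries H, OMe, the C4 carbonyl and the C2–C3 bond, which is what a diazoketone carbon holds after taking up methanol and an aldehyde. Cutting C3–OMe and C2–C3 gives a ring A aroyldiazomethane, methanol and the ring B aldehyde.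
- The ring A diazoketone comes from syringaldehyde (benzylation, Baeyer–Villiger, symmetric ortho-formylation, acetylation, Pinnick oxidation, acid chloride/CH2N2). The ring B aldehyde comes from isovanillin.

Key step: step 8

Assumption: the sense of induction of the zirconium–BINOL cocatalyst on this new substrate class cannot be predicted with certainty; the enantiomer of the ligand is chosen, on the result of the first experiment, so that the syn adduct 13 is favoured over its mirror image.

**Route**

Step 1
Reactants: 1 syringaldehyde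
Product: 2 4-(benzyloxy)-3,5-dimethoxybenzaldehyde
Conditions: BnBr, K2CO3, DMF, 60 °C
Reagents that add atoms: benzyl bromide BrCc1ccccc1
Why: Williamson etherification (SN2) of the potassium phenoxide with a primary benzylic bromide; the aldehyde is inert to K2CO3 in DMF.

Step 2
Reactants: 2 4-(benzyloxy)-3,5-dimethoxybenzaldehyde, 3 methanol
Product: 5 4-(benzyloxy)-3,5-dimethoxyphenol, via aryl formate 4 (not isolated)
Conditions: mCPBA, CH2Cl2, 0 °C to rt; then MeOH, K2CO3 (cat.), rt
Reagents that add atoms: 3-chloroperoxybenzoic acid OOC(=O)c1cccc(Cl)c1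
Why: Baeyer–Villiger (Dakin-type) oxidation in which the electron-rich aryl group migrates in preference to hydride, followed by transesterification of the labile aryl formate to methanol; benzyl and methyl ethers are untouched.

Step 3
Reactants: 5 4-(benzyloxy)-3,5-dimethoxyphenol
Product: 6 3-(benzyloxy)-6-hydroxy-2,4-dimethoxybenzaldehyde
Conditions: (CH2O)n, MgCl2, Et3N, MeCN, reflux; aq. HCl work-up
Reagents that add atoms: formaldehyde (from paraformaldehyde) C=O
Why: Casnati–Skattebøl ortho-formylation, in which the magnesium phenoxide delivers formaldehyde to the ortho carbon and a second formaldehyde oxidises the benzylic alkoxide by hydride transfer; the two ortho positions are equivalent by symmetry and the para position is blocked, so only one aldehyde can form.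

Step 4
Reactants: 6 3-(benzyloxy)-6-hydroxy-2,4-dimethoxybenzaldehyde
Product: 7 4-(benzyloxy)-2-formyl-3,5-dimethoxyphenyl acetate
Conditions: Ac2O, pyridine, DMAP (cat.), CH2Cl2, rt
Reagents that add atoms: acetic anhydride CC(=O)OC(C)=O
Why: DMAP-catalysed O-acylation of the phenol, which caps the only O–H of ring A ahead of the oxidation and carbenoid steps.

Step 5
Reactants: 7 4-(benzyloxy)-2-formyl-3,5-dimethoxyphenyl acetate
Product: 8 6-(acetyloxy)-3-(benzyloxy)-2,4-dimethoxybenzoic acid
Conditions: NaClO2, NaH2PO4, 2-methyl-2-butene, t-BuOH–H2O, 0 °C to rt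
Reagents that add atoms: sodium chlorite [Na+].[O-]Cl=O
Why: Pinnick oxidation of the aldehyde by chlorous acid at about pH 4, with 2-methyl-2-butene removing HOCl so that the electron-rich ring is not chlorinated and the aryl acetate is not hydrolysed.

Step 6
Reactants: 8 6-(acetyloxy)-3-(benzyloxy)-2,4-dimethoxybenzoic acid
Product: 10 4-(benzyloxy)-2-(2-diazoacetyl)-3,5-dimethoxyphenyl acetate, via aroyl chloride 9 (not isolated)
Conditions: (COCl)2, DMF (cat.), CH2Cl2, 0 °C to rt, evaporate; then CH2N2 (3 equiv), Et2O–THF, 0 °C to rt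
Reagents that add atoms: oxalyl chloride ClC(=O)C(Cl)=O (chlorine of 9 only); diazomethane C=[N+]=[N-]
Why: Vilsmeier-type activation of the acid to the acyl chloride, then C-acylation of diazomethane (first stage of an Arndt–Eistert sequence); excess diazomethane consumes HCl so that no chloromethyl ketone forms, and aryl esters and ethers do not react with diazomethane.

Step 7
Reactants: 11 isovanillin
Product: 12 3-(benzyloxy)-4-methoxybenzaldehyde
Conditions: BnBr, K2CO3, DMF, 60 °C
Reagents that add atoms: benzyl bromide BrCc1ccccc1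
Why: Williamson etherification (SN2) of the phenoxide; the benzyl group is removed in the last step together with the ring A benzyl ether.

Step 8
Reactants: 10 4-(benzyloxy)-2-(2-diazoacetyl)-3,5-dimethoxyphenyl acetate, 3 methanol, 12 3-(benzyloxy)-4-methoxybenzaldehyde
Product: 13 4-(benzyloxy)-2-[(2R,3S)-3-[3-(benzyloxy)-4-methoxyphenyl]-3-hydroxy-2-methoxypropanoyl]-3,5-dimethoxyphenyl acetate
Conditions: Rh2(OAc)4 (2 mol %), Zr(OBu)4 (15 mol %)/3,3'-diiodo-BINOL (30 mol %; the antipode that furnishes 13) pre-formed and freed of butanol in vacuo, 4 Å MS, CH2Cl2, 0 °C to rt; 10 and 3 (1.2 equiv) added by syringe pump to 12 (2 equiv)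
Reagents that add atoms: none
Why: Proposed new method: Rh2(OAc)4 expels N2 from 10 to give a divalent-rhodium carbenoid at the future C3, methanol adds through oxygen to give a protic oxonium ylide (a metal-bound enol), and this enol adds to the zirconium-bound aldehyde 12 before it can collapse by 1,2-proton shift, so that C3–OMe and C2–C3 form in one operation. The closest known reaction is the Rh2(OAc)4/chiral zirconium–BINOL cocatalysed three-component coupling of aryldiazoacetates, alcohols and aryl aldehydes (aldol-type trapping of an oxonium ylide); the use of a terminal aroyldiazomethane with an electron-rich aldehyde is the untested part. No ring is closed here; the open-chain adduct already holds every atom of ring A, ring B and the C2–C3–C4 chain. The syn relationship should follow from a closed, hydrogen-bonded transition state in which the enol has its OMe and enol oxygen cis and the aldehyde aryl group sits pseudo-equatorial, and the absolute configuration at C3 (R) and at the carbinol carbon (S) should follow from the BINOL ligands on zirconium, which shield one face of the bound aldehyde. The step needs intermolecular ylide formation with methanol and aldol trapping to win over simple O–H insertion: the acetate removes the only O–H of the substrate and makes the C8a oxygen non-nucleophilic, the C5 methyl ether can only give a strained, reversibly formed five-membered oxonium ylide because the 2,6-disubstituted aroyl group is twisted out of the ring plane, and slow addition of 10 to excess Lewis-acid-activated 12 keeps the ylide concentration low.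

Step 9
Reactants: 13 4-(benzyloxy)-2-[(2R,3S)-3-[3-(benzyloxy)-4-methoxyphenyl]-3-hydroxy-2-methoxypropanoyl]-3,5-dimethoxyphenyl acetate, 3 methanol
Product: 14 (2R,3S)-1-[3-(benzyloxy)-6-hydroxy-2,4-dimethoxyphenyl]-3-[3-(benzyloxy)-4-methoxyphenyl]-3-hydroxy-2-methoxypropan-1-one
Conditions: NH4OAc, MeOH, rt
Reagents that add atoms: none
Why: Near-neutral transesterification of the activated aryl acetate (the ortho-acyl phenoxide is a good leaving group) to methanol; without strong base the β-hydroxy ketone should escape retro-aldol cleavage and epimerisation at the α-methoxy carbon.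

Step 10
Reactants: 14 (2R,3S)-1-[3-(benzyloxy)-6-hydroxy-2,4-dimethoxyphenyl]-3-[3-(benzyloxy)-4-methoxyphenyl]-3-hydroxy-2-methoxypropan-1-one
Product: 15 (2R,3R)-6-(benzyloxy)-2-[3-(benzyloxy)-4-methoxyphenyl]-3,5,7-trimethoxy-2,3-dihydro-4H-chromen-4-one
Conditions: PPh3, DIAD, THF, 0 °C to rt
Reagents that add atoms: none
Why: Intramolecular Mitsunobu etherification (6-exo-tet SN2): the benzylic carbinol is activated as its oxyphosphonium ion and displaced by the phenoxide with inversion, which turns the (S)-carbinol into (2R) and gives the trans-2,3 diequatorial ring C, while C3 is not involved.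

Step 11
Reactants: 15 (2R,3R)-6-(benzyloxy)-2-[3-(benzyloxy)-4-methoxyphenyl]-3,5,7-trimethoxy-2,3-dihydro-4H-chromen-4-one
Product: 16 (2R,3R)-5,6-dihydroxy-2-(3-hydroxy-4-methoxyphenyl)-3,7-dimethoxy-2,3-dihydro-4H-chromen-4-one
Conditions: BCl3, C6HMe5, CH2Cl2, −78 °C to 0 °C; aq. NaHCO3 work-up
Reagents that add atoms: none
Why: BCl3 cleaves both benzyl ethers at low temperature (pentamethylbenzene traps the benzyl cations by Friedel–Crafts alkylation) and, through the six-membered boron chelate with the C4 carbonyl, the peri C5 methyl ether; the C7, C4' and aliphatic C3 methyl ethers lack this chelation and should persist at or below 0 °C, and neither stereocentre is touched.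

**Compound list**

1 | syringaldehyde (4-hydroxy-3,5-dimethoxybenzaldehyde) | COc1cc(C=O)cc(OC)c1O | starting material
2 | 4-(benzyloxy)-3,5-dimethoxybenzaldehyde | COc1cc(C=O)cc(OC)c1OCc1ccccc1 | intermediate
3 | methanol | CO | starting material
4 | 4-(benzyloxy)-3,5-dimethoxyphenyl formate | COc1cc(OC=O)cc(OC)c1OCc1ccccc1 | intermediate (not isolated)
5 | 4-(benzyloxy)-3,5-dimethoxyphenol | COc1cc(O)cc(OC)c1OCc1ccccc1 | intermediate
6 | 3-(benzyloxy)-6-hydroxy-2,4-dimethoxybenzaldehyde | COc1cc(O)c(C=O)c(OC)c1OCc1ccccc1 | intermediate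
7 | 4-(benzyloxy)-2-formyl-3,5-dimethoxyphenyl acetate | COc1cc(OC(C)=O)c(C=O)c(OC)c1OCc1ccccc1 | intermediate
8 | 6-(acetyloxy)-3-(benzyloxy)-2,4-dimethoxybenzoic acid | COc1cc(OC(C)=O)c(C(=O)O)c(OC)c1OCc1ccccc1 | intermediate
9 | 6-(acetyloxy)-3-(benzyloxy)-2,4-dimethoxybenzoyl chloride | COc1cc(OC(C)=O)c(C(=O)Cl)c(OC)c1OCc1ccccc1 | intermediate (not isolated)
10 | 4-(benzyloxy)-2-(2-diazoacetyl)-3,5-dimethoxyphenyl acetate | COc1cc(OC(C)=O)c(C(=O)C=[N+]=[N-])c(OC)c1OCc1ccccc1 | intermediate
11 | isovanillin (3-hydroxy-4-methoxybenzaldehyde) | COc1ccc(C=O)cc1O | starting material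
12 | 3-(benzyloxy)-4-methoxybenzaldehyde | COc1ccc(C=O)cc1OCc1ccccc1 | intermediate
13 | 4-(benzyloxy)-2-[(2R,3S)-3-[3-(benzyloxy)-4-methoxyphenyl]-3-hydroxy-2-methoxypropanoyl]-3,5-dimethoxyphenyl acetate (syn aldol) | COc1ccc([C@H](O)[C@@H](OC)C(=O)c2c(OC(C)=O)cc(OC)c(OCc3ccccc3)c2OC)cc1OCc1ccccc1 | intermediate
14 | (2R,3S)-1-[3-(benzyloxy)-6-hydroxy-2,4-dimethoxyphenyl]-3-[3-(benzyloxy)-4-methoxyphenyl]-3-hydroxy-2-methoxypropan-1-one | COc1ccc([C@H](O)[C@@H](OC)C(=O)c2c(O)cc(OC)c(OCc3ccccc3)c2OC)cc1OCc1ccccc1 | intermediate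
15 | (2R,3R)-6-(benzyloxy)-2-[3-(benzyloxy)-4-methoxyphenyl]-3,5,7-trimethoxy-2,3-dihydro-4H-chromen-4-one (trans) | COc1ccc([C@H]2Oc3cc(OC)c(OCc4ccccc4)c(OC)c3C(=O)[C@@H]2OC)cc1OCc1ccccc1 | intermediate
16 | (2R,3R)-5,6-dihydroxy-2-(3-hydroxy-4-methoxyphenyl)-3,7-dimethoxy-2,3-dihydro-4H-chromen-4-one (trans; CNP0393633.1) | COc1ccc([C@H]2Oc3cc(OC)c(O)c(O)c3C(=O)[C@@H]2OC)cc1O | target

**Step count**

Total: 11 steps. Longest linear sequence: 10 steps (steps 1–6, then 8–11); step 7 is the one-step side branch.

**Steps most likely to fail**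

1. Step 8 (Proposed new method). The oxonium ylide may collapse by 1,2-proton shift to plain O–H insertion before the weakly electrophilic, electron-rich aldehyde engages it. The carbenoid may also be intercepted by the neighbouring C5 methoxy oxygen, or the syn/anti and facial selectivity may be poor. The fallback uses known chemistry, sets out from aldehyde 12 and phenol 5, and returns to the route at 14. (R)-4-Benzyloxazolidin-2-one is N-acylated with methoxyacetyl chloride (n-BuLi, THF, −78 °C) to give (R)-4-benzyl-3-(methoxyacetyl)oxazolidin-2-one F1. Its Z-boron enolate (Bu2BOTf, Et3N, CH2Cl2, −78 to 0 °C) adds to 12 in an Evans syn-aldol reaction to give (R)-4-benzyl-3-[(2R,3S)-3-[3-(benzyloxy)-4-methoxyphenyl]-3-hydroxy-2-methoxypropanoyl]oxazolidin-2-one F2. Transamidation (Me3Al, MeNH(OMe)·HCl, THF) gives (2R,3S)-3-[3-(benzyloxy)-4-methoxyphenyl]-3-hydroxy-N,2-dimethoxy-N-methylpropanamide F3, and TESCl/imidazole gives its triethylsilyl ether (2R,3S)-3-[3-(benzyloxy)-4-methoxyphenyl]-N,2-dimethoxy-N-methyl-3-[(triethylsilyl)oxy]propanamide F4. In parallel, 5 is converted (MOMCl, i-Pr2NEt) into 2-(benzyloxy)-1,3-dimethoxy-5-(methoxymethoxy)benzene F5. Directed ortho-lithiation between the OMOM and OMe groups (n-BuLi, THF, 0 °C) gives [3-(benzyloxy)-2,4-dimethoxy-6-(methoxymethoxy)phenyl]lithium F6. This adds to F4 at −78 °C to give (2R,3S)-1-[3-(benzyloxy)-2,4-dimethoxy-6-(methoxymethoxy)phenyl]-3-[3-(benzyloxy)-4-methoxyphenyl]-2-methoxy-3-[(triethylsilyl)oxy]propan-1-one F7. Dilute HCl in THF then removes the TES and MOM groups to deliver 14.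

2. Step 10. The activated benzylic carbinol may undergo β-elimination toward the α-methoxy enone, or ionise so that SN2 fidelity is lost. The fallback sets out from 14 and returns at 15 without any new compound (F0). It abandons SN2 control in favour of an ionising dehydrative etherification (catalytic TfOH in (CF3)2CHOH–CH2Cl2, 0 °C). The 4-methoxy-stabilised benzylic cation is captured by the phenol, and the intact C3 stereocentre should steer C2 to the thermodynamically preferred trans-2,3 arrangement whatever the carbinol configuration.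

3. Step 11. BCl3 may over-cleave the C7, C4' or C3 methyl ethers, or open the benzylic C2–O1 bond with epimerisation. The fallback sets out from 15 and returns at 16 by separating the two deprotections. Neutral hydrogenolysis (H2, Pd/C, EtOAc, rt) removes both benzyl groups to give (2R,3R)-6-hydroxy-2-(3-hydroxy-4-methoxyphenyl)-3,5,7-trimethoxy-2,3-dihydro-4H-chromen-4-one F8. Chelation-controlled mono-demethylation of the peri C5 methyl ether (AlCl3, MeCN, rt) then gives 16.

**Further compounds**

F1 | step 8 | (R)-4-benzyl-3-(methoxyacetyl)oxazolidin-2-one | COCC(=O)N1[C@H](Cc2ccccc2)COC1=O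
F2 | step 8 | (R)-4-benzyl-3-[(2R,3S)-3-[3-(benzyloxy)-4-methoxyphenyl]-3-hydroxy-2-methoxypropanoyl]oxazolidin-2-one | COc1ccc([C@H](O)[C@@H](OC)C(=O)N2[C@H](Cc3ccccc3)COC2=O)cc1OCc1ccccc1
F3 | step 8 | (2R,3S)-3-[3-(benzyloxy)-4-methoxyphenyl]-3-hydroxy-N,2-dimethoxy-N-methylpropanamide | COc1ccc([C@H](O)[C@@H](OC)C(=O)N(C)OC)cc1OCc1ccccc1
F4 | step 8 | (2R,3S)-3-[3-(benzyloxy)-4-methoxyphenyl]-N,2-dimethoxy-N-methyl-3-[(triethylsilyl)oxy]propanamide | COc1ccc([C@H](O[Si](CC)(CC)CC)[C@@H](OC)C(=O)N(C)OC)cc1OCc1ccccc1
F5 | step 8 | 2-(benzyloxy)-1,3-dimethoxy-5-(methoxymethoxy)benzene | COCOc1cc(OC)c(OCc2ccccc2)c(OC)c1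
F6 | step 8 | [3-(benzyloxy)-2,4-dimethoxy-6-(methoxymethoxy)phenyl]lithium | [Li]c1c(OCOC)cc(OC)c(OCc2ccccc2)c1OC
F7 | step 8 | (2R,3S)-1-[3-(benzyloxy)-2,4-dimethoxy-6-(methoxymethoxy)phenyl]-3-[3-(benzyloxy)-4-methoxyphenyl]-2-methoxy-3-[(triethylsilyl)oxy]propan-1-one | COc1ccc([C@H](O[Si](CC)(CC)CC)[C@@H](OC)C(=O)c2c(OCOC)cc(OC)c(OCc3ccccc3)c2OC)cc1OCc1ccccc1
F0 | step 10 | none | none
F8 | step 11 | (2R,3R)-6-hydroxy-2-(3-hydroxy-4-methoxyphenyl)-3,5,7-trimethoxy-2,3-dihydro-4H-chromen-4-one | COc1ccc([C@H]2Oc3cc(OC)c(O)c(OC)c3C(=O)[C@@H]2OC)cc1O
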